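**Retrosynthetic overview** (ring atoms numbered as in carotenoids: C1 gem-dimethyl carbon, C3 carbinol, C5/C6 oxirane carbons, C7 the exocyclic vinyl carbon)

1. Last bonds: Suzuki–Miyaura coupling of dienyl iodide 13 (acetoxycyclohexenyl enyne half) with dienylboronate 28, which comes from Stille coupling of α-bromobutenolide 7 with alkenylstannane 27. All three coupling handles (I, Bpin, SnBu3) are made from aldehydes by Takai-type olefinations.
2. Ring order: the cyclohexene ring is bought ((4R,6R)-actinol). The butenolide is closed in step 2 (Sonogashira coupling/5-exo-dig lactonisation). The C1–C6 carbocycle of the epoxycyclohexanol is closed last, in step 15, and no ring is formed after it.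
3. Key step: intramolecular Darzens epoxy-annulation of the acyclic keto α-chloro ester 20. C5–C6 bond formation closes the carbocycle, and the alkoxide so created locks the 5,6-oxirane in the same operation; C5 and C6 are set from the single stereocentre C3.
4. Enabling feature: C3–OH and C5–O are 1,3-related (acetone aldol, so C5 is a methyl ketone), and the C5–C6 oxirane with C7 drawn as a carboxyl is a glycidic ester (C6 = α-chloro ester carbon). Quaternary C1 leaves that ester a single acidic hydrogen and pre-folds the chain.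
5. The activating tert-butyl ester becomes C7 of the target: it is reduced to the aldehyde and olefinated to the E-alkenylstannane.

Key step: step 15

Remark: compounds 17–20 are carried as mixtures of epimers at the CHCl carbon, which step 15 erases as an enolate; starting materials 1, 3, 8 and 14 are taken as purchasable.

Step 1
Reactants: 1 propiolic acid
Product: 2 (E)-2,3-dibromoprop-2-enoic acid
Conditions: Br2 (1.0 equiv), CHCl3, 0 °C to rt, dark
Reagents that add atoms: bromine, BrBr
Why: Electrophilic bromination of the alkyne by anti addition should give the E-dibromide, which holds CO2H and the β-bromine cis as the later lactonisation requires.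

Step 2
Reactants: 2 (E)-2,3-dibromoprop-2-enoic acid; 3 (E)-3-methylpent-2-en-4-yn-1-ol
Product: 5 (Z)-3-bromo-5-[(E)-4-hydroxy-2-methylbut-2-en-1-ylidene]furan-2(5H)-one, via enynoic acid 4 (not isolated)
Conditions: PdCl2(PPh3)2 (5 mol%), CuI (10 mol%), Et3N, MeCN, rt
Reagents that add atoms: none
Why: Sonogashira coupling should occur with retention at the more reactive β-C–Br bond, and the cis carboxyl group of 4 then adds anti across the metal-activated alkyne in a 5-exo-dig lactonisation that sets the Z-ylidene geometry and leaves the α-bromine as the later Stille handle.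

Step 3
Reactants: 5 (Z)-3-bromo-5-[(E)-4-hydroxy-2-methylbut-2-en-1-ylidene]furan-2(5H)-one
Product: 6 (E)-4-[(Z)-4-bromo-5-oxofuran-2(5H)-ylidene]-3-methylbut-2-enal
Conditions: activated MnO2 (excess), CH2Cl2, rt
Reagents that add atoms: none
Why: Allylic oxidation with MnO2 is selective for the primary allylic alcohol and leaves the bromobutenolide and both alkene geometries untouched.

Step 4
Reactants: 6 (E)-4-[(Z)-4-bromo-5-oxofuran-2(5H)-ylidene]-3-methylbut-2-enal
Product: 7 (Z)-3-bromo-5-[(2E,4E)-2-methyl-5-(4,4,5,5-tetramethyl-1,3,2-dioxaborolan-2-yl)penta-2,4-dien-1-ylidene]furan-2(5H)-one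
Conditions: Cl2CHB(pin) (2 equiv), CrCl2 (8 equiv), LiI (4 equiv), THF, rt
Reagents that add atoms: 2-(dichloromethyl)-4,4,5,5-tetramethyl-1,3,2-dioxaborolane, ClC(Cl)B1OC(C)(C)C(C)(C)O1
Why: Takai–Utimoto boryl-olefination: the gem-dichromium reagent formed from Cl2CHB(pin) and divalent chromium adds to the aldehyde and eliminates to the E-alkenylboronate, while the alkenyl bromide is inert to CrCl2 in the absence of a nickel catalyst.

Step 5
Reactants: 8 (4R,6R)-4-hydroxy-2,2,6-trimethylcyclohexan-1-one ((4R,6R)-actinol)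
Product: 9 (1R,3R)-3,5,5-trimethyl-4-oxocyclohexyl acetate
Conditions: Ac2O, pyridine, DMAP (cat.), CH2Cl2, rt
Reagents that add atoms: acetic anhydride, CC(=O)OC(C)=O
Why: Acylation of the secondary alcohol under nucleophilic catalysis installs the acetate of the target at the outset and leaves the R carbinol centre untouched.

Step 6
Reactants: 9 (1R,3R)-3,5,5-trimethyl-4-oxocyclohexyl acetate
Product: 10 (R)-4-acetoxy-2,6,6-trimethylcyclohex-1-en-1-yl trifluoromethanesulfonate
Conditions: Tf2O, 2,6-di-tert-butyl-4-methylpyridine, CH2Cl2, 0 °C to rt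
Reagents that add atoms: trifluoromethanesulfonic anhydride, O=S(=O)(OS(=O)(=O)C(F)(F)F)C(F)(F)F
Why: Enol triflate formation under non-basic conditions: the ketone can enolise only toward the methyl-bearing carbon (the other α-carbon is quaternary), so one triflate results, the acetate survives, and the now superfluous methyl-bearing stereocentre is erased.

Step 7
Reactants: 10 (R)-4-acetoxy-2,6,6-trimethylcyclohex-1-en-1-yl trifluoromethanesulfonate; 3 (E)-3-methylpent-2-en-4-yn-1-ol
Product: 11 (R)-4-[(E)-5-hydroxy-3-methylpent-3-en-1-yn-1-yl]-3,5,5-trimethylcyclohex-3-en-1-yl acetate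
Conditions: Pd(PPh3)4 (5 mol%), CuI (10 mol%), i-Pr2NH, DMF, rt to 45 °C
Reagents that add atoms: none
Why: Sonogashira coupling of the enol triflate with the terminal alkyne builds the ring-to-chain bond and carries the E-trisubstituted alkene of 3 into the product unchanged.

Step 8
Reactants: 11 (R)-4-[(E)-5-hydroxy-3-methylpent-3-en-1-yn-1-yl]-3,5,5-trimethylcyclohex-3-en-1-yl acetate
Product: 12 (R)-3,5,5-trimethyl-4-[(E)-3-methyl-5-oxopent-3-en-1-yn-1-yl]cyclohex-3-en-1-yl acetate
Conditions: activated MnO2 (excess), CH2Cl2, rt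
Reagents that add atoms: none
Why: Allylic oxidation with MnO2 gives the enynal without affecting the acetate or the alkene geometry.

Step 9
Reactants: 12 (R)-3,5,5-trimethyl-4-[(E)-3-methyl-5-oxopent-3-en-1-yn-1-yl]cyclohex-3-en-1-yl acetate
Product: 13 (R)-4-[(3E,5E)-6-iodo-3-methylhexa-3,5-dien-1-yn-1-yl]-3,5,5-trimethylcyclohex-3-en-1-yl acetate
Conditions: CHI3 (2 equiv), CrCl2 (6 equiv), THF/1,4-dioxane (1:6), 0 °C to rt, dark
Reagents that add atoms: iodoform, IC(I)I
Why: Takai olefination with CHI3 and CrCl2 converts the aldehyde into the E-alkenyl iodide by anti elimination from the adduct of the gem-dichromium reagent.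

Step 10
Reactants: 14 3,3-dimethylpent-4-enoic acid
Product: 15 tert-butyl 3,3-dimethylpent-4-enoate
Conditions: tert-butyl 2,2,2-trichloroacetimidate (2 equiv), CH2Cl2/cyclohexane, rt
Reagents that add atoms: tert-butyl 2,2,2-trichloroacetimidate, CC(C)(C)OC(=N)C(Cl)(Cl)Cl
Why: tert-Butyl ester formation by O-alkylation of the acid with the trichloroacetimidate gives the bulky ester that the Darzens step needs and avoids strong acid that could lactonise the acid onto its own alkene.

Step 11
Reactants: 15 tert-butyl 3,3-dimethylpent-4-enoate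
Product: 17 tert-butyl 2-chloro-3,3-dimethylpent-4-enoate (racemic), via lithium ester enolate 16 (not isolated)
Conditions: LiN(i-Pr)2 (1.1 equiv), THF, −78 °C; then cannulated into C2Cl6 (1.3 equiv), THF, −78 °C
Reagents that add atoms: hexachloroethane, ClC(Cl)(Cl)C(Cl)(Cl)Cl
Why: Ester enolate chlorination: the ester CH2 is the only acidic position and its lithium enolate takes up Cl+ from C2Cl6; the new CHCl centre is racemic, which is harmless because step 15 re-forms the enolate.

Step 12
Reactants: 17 tert-butyl 2-chloro-3,3-dimethylpent-4-enoate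
Product: 18 tert-butyl 2-chloro-3,3-dimethyl-5-oxopentanoate
Conditions: PdCl2(PhCN)2 (12 mol%), CuCl2·2H2O (12 mol%), AgNO2 (6 mol%), t-BuOH/MeNO2 (15:1), O2 (1 atm), rt
Reagents that add atoms: dioxygen, O=O
Why: Nitrite-modified, aldehyde-selective Wacker oxidation: the quaternary allylic carbon disfavours Markovnikov attack, so oxygen should be delivered to the terminal carbon to give the aldehyde.

Step 13
Reactants: 18 tert-butyl 2-chloro-3,3-dimethyl-5-oxopentanoate
Product: 19 tert-butyl (5S)-2-chloro-5-hydroxy-3,3-dimethyl-7-oxooctanoate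
Conditions: (S)-N-[(S)-1-hydroxy-4-methyl-1,1-diphenylpentan-2-yl]pyrrolidine-2-carboxamide (10 mol%), acetone (solvent), −25 °C
Reagents that add atoms: acetone, CC(C)=O
Why: Direct asymmetric aldol addition of acetone by enamine catalysis: the L-proline-derived amide directs the acetone enamine to one face of the aldehyde through hydrogen bonding, which should set the carbinol centre as S (the later C3 of the ring).

Step 14
Reactants: 19 tert-butyl (5S)-2-chloro-5-hydroxy-3,3-dimethyl-7-oxooctanoate
Product: 20 tert-butyl (5S)-5-[(tert-butyldimethylsilyl)oxy]-2-chloro-3,3-dimethyl-7-oxooctanoate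
Conditions: TBSCl, imidazole, DMF, rt
Reagents that add atoms: tert-butyldimethylsilyl chloride, CC(C)(C)[Si](C)(C)Cl
Why: Silyl ether formation at the secondary alcohol blocks retro-aldol and lactonisation pathways and supplies the bulky equatorial group that steers the ring closure.

Step 15
Reactants: 20 tert-butyl (5S)-5-[(tert-butyldimethylsilyl)oxy]-2-chloro-3,3-dimethyl-7-oxooctanoate
Product: 23 tert-butyl (1S,4S,6R)-4-[(tert-butyldimethylsilyl)oxy]-2,2,6-trimethyl-7-oxabicyclo[4.1.0]heptane-1-carboxylate, via potassium ester enolate 21 (not isolated), via ring-closed chloro-alkoxide 22 (not isolated)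
Conditions: KOt-Bu (1.2 equiv), THF/t-BuOH (10:1), 0.02 M, −60 to −20 °C
Reagents that add atoms: none
Why: KOt-Bu reversibly deprotonates the α-chloro ester C–H (both epimers of 20 give the same enolate 21), the enolate carbon adds to the methyl ketone in a 6-(enolexo)-exo-trig aldol closure that forms the carbocycle as chloro-alkoxide 22, and the alkoxide then displaces the neighbouring chloride with inversion (3-exo-tet SN2) to lock the oxirane, i.e. an intramolecular Darzens glycidic ester condensation. The closest known reaction type is the Darzens reaction of tert-butyl α-chloro esters with ketones under KOt-Bu, including its intramolecular variants that deliver epoxide-fused rings. Both new stereocentres (the two fully substituted oxirane carbons) are controlled by the silyloxy-bearing centre: only the chair that keeps OTBS and the ketone-derived methyl equatorial (oxygen axial, no 1,3-diaxial Me/Me contact with the gem-dimethyl carbon) can hold O− and Cl trans-diaxial, so the oxirane forms anti to OTBS with the ester syn to it, while aldolates with O− and Cl cis cannot close and revert by retro-aldol. The step needs enolisation of the ester to win over the chemistry of the ketone enolates (β-elimination of silanolate from the CH2 next to the silyloxy carbon, Claisen closure), and it needs the congested C–C bond to form at all. These are secured by the more acidic α-chloro ester C–H, the quaternary carbon that leaves this ester a single acidic hydrogen and pre-folds the chain (gem-dialkyl effect), the tert-butyl ester that resists acyl attack, low temperature and dilution, and the irreversible oxirane closure that drains the reversible aldol.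

Step 16
Reactants: 23 tert-butyl (1S,4S,6R)-4-[(tert-butyldimethylsilyl)oxy]-2,2,6-trimethyl-7-oxabicyclo[4.1.0]heptane-1-carboxylate
Product: 24 [(1R,4S,6R)-4-[(tert-butyldimethylsilyl)oxy]-2,2,6-trimethyl-7-oxabicyclo[4.1.0]heptan-1-yl]methanol
Conditions: i-Bu2AlH (3 equiv), CH2Cl2, −78 to −40 °C; aqueous KNaC4H4O6 (tartrate) work-up
Reagents that add atoms: none
Why: Hydride reduction of the tert-butyl ester with excess i-Bu2AlH gives the primary alcohol, while the tetrasubstituted oxirane and the silyl ether are not attacked at low temperature.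

Step 17
Reactants: 24 [(1R,4S,6R)-4-[(tert-butyldimethylsilyl)oxy]-2,2,6-trimethyl-7-oxabicyclo[4.1.0]heptan-1-yl]methanol
Product: 25 (1S,4S,6R)-4-[(tert-butyldimethylsilyl)oxy]-2,2,6-trimethyl-7-oxabicyclo[4.1.0]heptane-1-carbaldehyde
Conditions: (n-Pr4N)RuO4 (5 mol%), N-methylmorpholine N-oxide, 4 Å molecular sieves, CH2Cl2, rt
Reagents that add atoms: none
Why: Ley–Griffith oxidation with catalytic perruthenate converts the neopentyl-type primary alcohol into the non-enolisable aldehyde under neutral conditions that spare the oxirane.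

Step 18
Reactants: 25 (1S,4S,6R)-4-[(tert-butyldimethylsilyl)oxy]-2,2,6-trimethyl-7-oxabicyclo[4.1.0]heptane-1-carbaldehyde
Product: 26 tert-butyldimethyl{[(1R,3S,6S)-1,5,5-trimethyl-6-[(E)-2-(tributylstannyl)ethenyl]-7-oxabicyclo[4.1.0]heptan-3-yl]oxy}silane
Conditions: Bu3SnCHBr2 (2 equiv), CrCl2 (8 equiv), LiI (4 equiv), THF/DMF, rt
Reagents that add atoms: (dibromomethyl)tributylstannane, CCCC[Sn](CCCC)(CCCC)C(Br)Br
Why: Takai-type stannyl-olefination: Bu3SnCHBr2 and divalent chromium form a gem-dichromium reagent that adds to the aldehyde and eliminates to the E-alkenylstannane without basic or strongly acidic reagents near the oxirane.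

Step 19
Reactants: 26 tert-butyldimethyl{[(1R,3S,6S)-1,5,5-trimethyl-6-[(E)-2-(tributylstannyl)ethenyl]-7-oxabicyclo[4.1.0]heptan-3-yl]oxy}silane
Product: 27 (1R,3S,6S)-1,5,5-trimethyl-6-[(E)-2-(tributylstannyl)ethenyl]-7-oxabicyclo[4.1.0]heptan-3-ol
Conditions: n-Bu4NF (1.5 equiv), THF, 0 °C to rt
Reagents that add atoms: none
Why: Fluoride-mediated desilylation frees the secondary alcohol before the couplings, so that no deprotection is needed later beside the acetate and the polyene; alkenylstannane and oxirane are stable to fluoride.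

Step 20
Reactants: 27 (1R,3S,6S)-1,5,5-trimethyl-6-[(E)-2-(tributylstannyl)ethenyl]-7-oxabicyclo[4.1.0]heptan-3-ol; 7 (Z)-3-bromo-5-[(2E,4E)-2-methyl-5-(4,4,5,5-tetramethyl-1,3,2-dioxaborolan-2-yl)penta-2,4-dien-1-ylidene]furan-2(5H)-one
Product: 28 (Z)-3-{(E)-2-[(1S,4S,6R)-4-hydroxy-2,2,6-trimethyl-7-oxabicyclo[4.1.0]heptan-1-yl]ethenyl}-5-[(2E,4E)-2-methyl-5-(4,4,5,5-tetramethyl-1,3,2-dioxaborolan-2-yl)penta-2,4-dien-1-ylidene]furan-2(5H)-one
Conditions: Pd2(dba)3 (5 mol%), AsPh3 (40 mol%), NMP, rt to 40 °C, dark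
Reagents that add atoms: none
Why: Stille coupling: zerovalent palladium inserts into the activated C–Br bond of the α-bromobutenolide and transmetallation from tin proceeds with retention of the E geometry, while the pinacol boronate stays untouched because no base is present.

Step 21
Reactants: 28 (Z)-3-{(E)-2-[(1S,4S,6R)-4-hydroxy-2,2,6-trimethyl-7-oxabicyclo[4.1.0]heptan-1-yl]ethenyl}-5-[(2E,4E)-2-methyl-5-(4,4,5,5-tetramethyl-1,3,2-dioxaborolan-2-yl)penta-2,4-dien-1-ylidene]furan-2(5H)-one; 13 (R)-4-[(3E,5E)-6-iodo-3-methylhexa-3,5-dien-1-yn-1-yl]-3,5,5-trimethylcyclohex-3-en-1-yl acetate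
Product: 29 target CNP0337675.1
Conditions: Pd(PPh3)4 (10 mol%), TlOEt (1.8 equiv), THF/H2O (3:1), rt, dark
Reagents that add atoms: none
Why: Suzuki–Miyaura coupling: oxidative addition into the dienyl iodide and thallium-ethoxide-accelerated transmetallation of the dienylboronate join the halves at room temperature with retention of both alkene geometries, fast enough to spare the acetate, butenolide and oxirane.

**Compound list**

1 | propiolic acid | C#CC(=O)O | starting material
2 | (E)-2,3-dibromoprop-2-enoic acid | OC(=O)/C(Br)=C\Br | intermediate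
3 | (E)-3-methylpent-2-en-4-yn-1-ol | C#C/C(C)=C/CO | starting material
4 | (2E,6E)-2-bromo-8-hydroxy-6-methylocta-2,6-dien-4-ynoic acid | OC(=O)/C(Br)=C\C#C/C(C)=C/CO | intermediate
5 | (Z)-3-bromo-5-[(E)-4-hydroxy-2-methylbut-2-en-1-ylidene]furan-2(5H)-one | OC/C=C(C)/C=C1C=C(Br)C(=O)O/1 | intermediate
6 | (E)-4-[(Z)-4-bromo-5-oxofuran-2(5H)-ylidene]-3-methylbut-2-enal | O=C/C=C(C)/C=C1C=C(Br)C(=O)O/1 | intermediate
7 | (Z)-3-bromo-5-[(2E,4E)-2-methyl-5-(4,4,5,5-tetramethyl-1,3,2-dioxaborolan-2-yl)penta-2,4-dien-1-ylidene]furan-2(5H)-one | CC1(C)OB(/C=C/C=C(C)/C=C2C=C(Br)C(=O)O/2)OC1(C)C | intermediate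
8 | (4R,6R)-4-hydroxy-2,2,6-trimethylcyclohexan-1-one ((4R,6R)-actinol) | O[C@@H]1C[C@@H](C)C(=O)C(C)(C)C1 | starting material
9 | (1R,3R)-3,5,5-trimethyl-4-oxocyclohexyl acetate | CC(=O)O[C@@H]1C[C@@H](C)C(=O)C(C)(C)C1 | intermediate
10 | (R)-4-acetoxy-2,6,6-trimethylcyclohex-1-en-1-yl trifluoromethanesulfonate | CC(=O)O[C@@H]1CC(C)=C(OS(=O)(=O)C(F)(F)F)C(C)(C)C1 | intermediate
11 | (R)-4-[(E)-5-hydroxy-3-methylpent-3-en-1-yn-1-yl]-3,5,5-trimethylcyclohex-3-en-1-yl acetate | CC(=O)O[C@@H]1CC(C)=C(C#C/C(C)=C/CO)C(C)(C)C1 | intermediate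
12 | (R)-3,5,5-trimethyl-4-[(E)-3-methyl-5-oxopent-3-en-1-yn-1-yl]cyclohex-3-en-1-yl acetate | CC(=O)O[C@@H]1CC(C)=C(C#C/C(C)=C/C=O)C(C)(C)C1 | intermediate
13 | (R)-4-[(3E,5E)-6-iodo-3-methylhexa-3,5-dien-1-yn-1-yl]-3,5,5-trimethylcyclohex-3-en-1-yl acetate | CC(=O)O[C@@H]1CC(C)=C(C#C/C(C)=C/C=C/I)C(C)(C)C1 | intermediate
14 | 3,3-dimethylpent-4-enoic acid | C=CC(C)(C)CC(=O)O | starting material
15 | tert-butyl 3,3-dimethylpent-4-enoate | C=CC(C)(C)CC(=O)OC(C)(C)C | intermediate
16 | lithium enolate of tert-butyl 3,3-dimethylpent-4-enoate | [Li+].C=CC(C)(C)C=C([O-])OC(C)(C)C | intermediate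
17 | tert-butyl 2-chloro-3,3-dimethylpent-4-enoate (racemic) | C=CC(C)(C)C(Cl)C(=O)OC(C)(C)C | intermediate
18 | tert-butyl 2-chloro-3,3-dimethyl-5-oxopentanoate (racemic) | O=CCC(C)(C)C(Cl)C(=O)OC(C)(C)C | intermediate
19 | tert-butyl (5S)-2-chloro-5-hydroxy-3,3-dimethyl-7-oxooctanoate (both C2 epimers) | CC(=O)C[C@@H](O)CC(C)(C)C(Cl)C(=O)OC(C)(C)C | intermediate
20 | tert-butyl (5S)-5-[(tert-butyldimethylsilyl)oxy]-2-chloro-3,3-dimethyl-7-oxooctanoate (both C2 epimers) | CC(=O)C[C@@H](O[Si](C)(C)C(C)(C)C)CC(C)(C)C(Cl)C(=O)OC(C)(C)C | intermediate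
21 | potassium ester enolate of 20 | [K+].CC(=O)C[C@@H](O[Si](C)(C)C(C)(C)C)CC(C)(C)C(Cl)=C([O-])OC(C)(C)C | intermediate
22 | potassium alkoxide of tert-butyl (1R,4S,6R)-4-[(tert-butyldimethylsilyl)oxy]-1-chloro-6-hydroxy-2,2,6-trimethylcyclohexane-1-carboxylate (O− and Cl trans-diaxial) | [K+].CC(C)(C)OC(=O)[C@]1(Cl)[C@@]([O-])(C)C[C@@H](O[Si](C)(C)C(C)(C)C)CC1(C)C | intermediate
23 | tert-butyl (1S,4S,6R)-4-[(tert-butyldimethylsilyl)oxy]-2,2,6-trimethyl-7-oxabicyclo[4.1.0]heptane-1-carboxylate | CC(C)(C)OC(=O)[C@@]12O[C@]1(C)C[C@@H](O[Si](C)(C)C(C)(C)C)CC2(C)C | intermediate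
24 | [(1R,4S,6R)-4-[(tert-butyldimethylsilyl)oxy]-2,2,6-trimethyl-7-oxabicyclo[4.1.0]heptan-1-yl]methanol | OC[C@@]12O[C@]1(C)C[C@@H](O[Si](C)(C)C(C)(C)C)CC2(C)C | intermediate
25 | (1S,4S,6R)-4-[(tert-butyldimethylsilyl)oxy]-2,2,6-trimethyl-7-oxabicyclo[4.1.0]heptane-1-carbaldehyde | O=C[C@@]12O[C@]1(C)C[C@@H](O[Si](C)(C)C(C)(C)C)CC2(C)C | intermediate
26 | tert-butyldimethyl{[(1R,3S,6S)-1,5,5-trimethyl-6-[(E)-2-(tributylstannyl)ethenyl]-7-oxabicyclo[4.1.0]heptan-3-yl]oxy}silane | CCCC[Sn](CCCC)(CCCC)/C=C/[C@@]12O[C@]1(C)C[C@@H](O[Si](C)(C)C(C)(C)C)CC2(C)C | intermediate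
27 | (1R,3S,6S)-1,5,5-trimethyl-6-[(E)-2-(tributylstannyl)ethenyl]-7-oxabicyclo[4.1.0]heptan-3-ol | CCCC[Sn](CCCC)(CCCC)/C=C/[C@@]12O[C@]1(C)C[C@@H](O)CC2(C)C | intermediate
28 | (Z)-3-{(E)-2-[(1S,4S,6R)-4-hydroxy-2,2,6-trimethyl-7-oxabicyclo[4.1.0]heptan-1-yl]ethenyl}-5-[(2E,4E)-2-methyl-5-(4,4,5,5-tetramethyl-1,3,2-dioxaborolan-2-yl)penta-2,4-dien-1-ylidene]furan-2(5H)-one | CC1(C)OB(/C=C/C=C(C)/C=C2C=C(/C=C/[C@@]34O[C@]3(C)C[C@@H](O)CC4(C)C)C(=O)O/2)OC1(C)C | intermediate
29 | target CNP0337675.1: the (3S,5R,6S)-epoxycyclohexanol / (R)-acetoxycyclohexenyl-ethynyl norcarotenoid with all-E chain and Z-ylidenebutenolide | CC(=O)O[C@@H]1CC(C)=C(C#C/C(C)=C/C=C/C=C/C=C(C)/C=C2C=C(/C=C/[C@@]34O[C@]3(C)C[C@@H](O)CC4(C)C)C(=O)O/2)C(C)(C)C1 | target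

**Step count and risks**

Total: 21 steps. Longest linear sequence: 12 steps (14 → 15 → 17 → 18 → 19 → 20 → 23 → 24 → 25 → 26 → 27 → 28 → 29; steps 10–21).

Steps most likely to fail:

1. Step 15. The ketone may enolise toward the CH2 next to the silyloxy carbon and lose silanolate by β-elimination, or the retro-aldol may outrun oxirane closure at the congested centre. The fallback generates the chloro enolate by reduction instead of by base; it sets out from chloro ester 17 and comes back at glycidic ester 23. A second enolate chlorination of 17 (LiN(i-Pr)2, THF, −78 °C; C2Cl6) would give tert-butyl 2,2-dichloro-3,3-dimethylpent-4-enoate F1. The Wacker oxidation, aldol addition and silylation of steps 12 to 14 would then give dichloro aldehyde F2, dichloro aldol F3 and dichloro keto ester F4. SmI2 (2.2 equiv, THF, −78 °C) would reduce one C–Cl bond of F4 to a samarium α-chloro enolate (Reformatsky-type, the ketone never meets a base), and its chelated aldol ring closure should give chlorohydrin F5. K2CO3 in MeOH would then close the oxirane to 23.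

2. Step 13. Facial selectivity or conversion of the enamine aldol may be poor with this α-unbranched aldehyde, and the aldol may dehydrate. The fallback is a reagent-controlled allylboration; it sets out from aldehyde 18 and comes back at aldol 19. (+)-Ipc2B(2-methylallyl), made from (+)-Ipc2BOMe and CH2=C(CH3)CH2MgCl (Et2O, −78 °C; NaBO3 work-up), is the borane enantiomer expected to give tert-butyl (5R)-2-chloro-5-hydroxy-3,3,7-trimethyloct-7-enoate F6 (same spatial arrangement as 19; the descriptor changes only through the priorities). Ozonolysis (O3, CH2Cl2/MeOH, −78 °C; Me2S) would then give 19.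

3. Step 18. Addition of the bulky gem-dimetallic reagent to the neopentyl-type, α-oxygenated aldehyde may be slow, and long exposure to chromium salts may open the oxirane. The fallback is alkyne homologation followed by hydrometallation; it sets out from aldehyde 25 and comes back at stannane 26. Seyferth–Gilbert homologation with dimethyl (1-diazo-2-oxopropyl)phosphonate (K2CO3, MeOH, 0 °C to rt) would give ethynyl epoxide F7. Syn hydrostannation (Bu3SnH, PdCl2(PPh3)2 cat., THF, 0 °C), directed to the terminal carbon by the fully substituted propargylic centre, would give 26.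

**Further compounds**

F1 | step 15 | tert-butyl 2,2-dichloro-3,3-dimethylpent-4-enoate | C=CC(C)(C)C(Cl)(Cl)C(=O)OC(C)(C)C
F2 | step 15 | tert-butyl 2,2-dichloro-3,3-dimethyl-5-oxopentanoate | O=CCC(C)(C)C(Cl)(Cl)C(=O)OC(C)(C)C
F3 | step 15 | tert-butyl (5S)-2,2-dichloro-5-hydroxy-3,3-dimethyl-7-oxooctanoate | CC(=O)C[C@@H](O)CC(C)(C)C(Cl)(Cl)C(=O)OC(C)(C)C
F4 | step 15 | tert-butyl (5S)-5-[(tert-butyldimethylsilyl)oxy]-2,2-dichloro-3,3-dimethyl-7-oxooctanoate | CC(=O)C[C@@H](O[Si](C)(C)C(C)(C)C)CC(C)(C)C(Cl)(Cl)C(=O)OC(C)(C)C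
F5 | step 15 | tert-butyl (1R,4S,6R)-4-[(tert-butyldimethylsilyl)oxy]-1-chloro-6-hydroxy-2,2,6-trimethylcyclohexane-1-carboxylate | CC(C)(C)OC(=O)[C@]1(Cl)[C@@](O)(C)C[C@@H](O[Si](C)(C)C(C)(C)C)CC1(C)C
F6 | step 13 | tert-butyl (5R)-2-chloro-5-hydroxy-3,3,7-trimethyloct-7-enoate (both C2 epimers) | CC(=C)C[C@@H](O)CC(C)(C)C(Cl)C(=O)OC(C)(C)C
F7 | step 18 | tert-butyl{[(1R,3S,6R)-6-ethynyl-1,5,5-trimethyl-7-oxabicyclo[4.1.0]heptan-3-yl]oxy}dimethylsilane | C#C[C@@]12O[C@]1(C)C[C@@H](O[Si](C)(C)C(C)(C)C)CC2(C)C
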